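**Plan**

- Retrosynthesis: first the angelate C–O bond is cut. Then both bonds that tie ring A to ring B are cut together, namely carbinol carbon to ring-fusion sp2 carbon and CH(CH3) carbon to quaternary carbon. This gives a 3-bromo-4-methylphenol that already carries the (S)-propanoic acid, and (S)-2-methyl-2,3-dihydrofuran.
- Enabling feature: ring B is a cross-conjugated cyclohexa-2,5-dienone whose quaternary methyl carbon is para to the C=O, i.e. a dearomatised para-cresol. The four-carbon bridge of ring A carries its oxygen and its methyl on the two end carbons, cis to each other, which are the two C–O carbons of a 2,5-dihydrofuran.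
- Forward: ring B is present from the start as the arene. One Pd domino (Heck arylation of the dihydrofuran, then Pd-allyl ring opening with attack of the phenol para carbon) builds ring A and turns the arene into the dienone. Esterification, hydrogenation of the ring-A alkene and angeloylation finish the route.
- Stereochemistry: the side-chain centre comes from Rh-catalysed asymmetric hydroformylation. The CH(CH3) centre comes from (S)-2-methyloxirane and is carried over with net retention. The carbinol centre comes from Heck addition anti to that methyl. The quaternary centre comes from the half-chair ring closure.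

Key step: step 9

Remark on the chemistry: the side-chain acid is kept free (carboxylate under basic conditions) until ring B is dearomatised, because an ortho-hydroxyaryl propanoate ester can close to a 3-methylbenzofuran-2-one whose α-centre epimerises easily.

**Route**

Step 1
Reactants: 1 3-bromo-4-methylphenol
Product: 2 4-bromo-2-hydroxy-5-methylbenzaldehyde
Conditions: MgCl2, Et3N, (CH2O)n, MeCN, reflux; aq. HCl
Reagents that add atoms: paraformaldehyde (as formaldehyde) C=O
Why: Magnesium-mediated ortho-formylation of a phenol (Casnati–Skattebøl reaction), in which the magnesium phenoxide delivers formaldehyde to the ortho carbon and a second formaldehyde takes up the hydride; of the two ortho positions the one not flanked by bromine should react.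

Step 2
Reactants: 2 4-bromo-2-hydroxy-5-methylbenzaldehyde
Product: 3 4-bromo-2-[(tert-butyldimethylsilyl)oxy]-5-methylbenzaldehyde
Conditions: TBSCl, imidazole, DMF, rt
Reagents that add atoms: tert-butyldimethylsilyl chloride CC(C)(C)[Si](C)(C)Cl
Why: Silylation of the phenol (substitution at silicon) masks the acidic OH for the Wittig, hydroformylation and chlorite steps.

Step 3
Reactants: 3 4-bromo-2-[(tert-butyldimethylsilyl)oxy]-5-methylbenzaldehyde
Product: 4 (5-bromo-2-ethenyl-4-methylphenoxy)(tert-butyl)dimethylsilane
Conditions: Ph3PCH3Br, KOtBu, THF, 0 °C to rt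
Reagents that add atoms: methyltriphenylphosphonium bromide C[P+](c1ccccc1)(c1ccccc1)c1ccccc1.[Br-]
Why: Wittig methylenation of the aryl aldehyde gives the styrene, and an alkoxide base avoids bromine–metal exchange at the aryl bromide.

Step 4
Reactants: 4 (5-bromo-2-ethenyl-4-methylphenoxy)(tert-butyl)dimethylsilane
Product: 5 (2S)-2-[4-bromo-2-[(tert-butyldimethylsilyl)oxy]-5-methylphenyl]propanal
Conditions: Rh(acac)(CO)2 (0.5 mol%), Ph-BPE (the enantiomer that gives the S aldehyde), CO/H2 (1:1, 10 bar), toluene, 60 °C
Reagents that add atoms: carbon monoxide [C-]#[O+]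
Why: Rh-catalysed asymmetric hydroformylation of a vinylarene, in which Rh–H adds to give the benzylic (branched) rhodium alkyl and the chiral bisphospholane selects the alkene face, so the side-chain stereocentre is set by catalyst control.

Step 5
Reactants: 5 (2S)-2-[4-bromo-2-[(tert-butyldimethylsilyl)oxy]-5-methylphenyl]propanal
Product: 6 (2S)-2-[4-bromo-2-[(tert-butyldimethylsilyl)oxy]-5-methylphenyl]propanoic acid
Conditions: NaClO2, NaH2PO4, 2-methylbut-2-ene, t-BuOH/H2O, 0 °C
Reagents that add atoms: sodium chlorite [Na+].[O-]Cl=O
Why: Pinnick oxidation converts the aldehyde to the acid under buffered, non-enolising conditions, so the α-aryl stereocentre should be kept, and the alkene scavenges the hypochlorous acid that would chlorinate the arene.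

Step 6
Reactants: 6 (2S)-2-[4-bromo-2-[(tert-butyldimethylsilyl)oxy]-5-methylphenyl]propanoic acid
Product: 7 (2S)-2-(4-bromo-2-hydroxy-5-methylphenyl)propanoic acid
Conditions: TBAF (2.2 equiv), THF, 0 °C; cold aq. HCl to pH 3
Reagents that add atoms: none
Why: Fluoride cleaves the aryl silyl ether (strong Si–F bond) while the acid is present as its carboxylate, which cannot lactonise onto the free phenol.

Step 7
Reactants: 8 (S)-2-methyloxirane
Product: 9 (2S)-pent-4-yn-2-ol
Conditions: lithium acetylide–ethylenediamine complex, DMSO, 0 °C to rt
Reagents that add atoms: lithium acetylide ethylenediamine complex [Li]C#C.NCCN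
Why: SN2 opening of the epoxide at its unsubstituted carbon by the acetylide leaves the stereocentre untouched.

Step 8
Reactants: 9 (2S)-pent-4-yn-2-ol
Product: 10 (2S)-2-methyl-2,3-dihydrofuran
Conditions: Mo(CO)6 (20 mol%), Et3N, Et2O, hν (350 nm), rt; distillation
Reagents that add atoms: none
Why: Alkynol cycloisomerisation through a molybdenum vinylidene (5-endo attack of the hydroxyl on the carbene carbon) gives the endocyclic enol ether without touching the stereocentre.

Step 9
Reactants: 7 (2S)-2-(4-bromo-2-hydroxy-5-methylphenyl)propanoic acid; 10 (2S)-2-methyl-2,3-dihydrofuran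
Product: 12 (2S)-2-[(5R,8S,8aS)-5-hydroxy-8,8a-dimethyl-3-oxo-3,5,8,8a-tetrahydronaphthalen-2-yl]propanoic acid, via trans-dihydrofuran Heck adduct 11 (not isolated)
Conditions: Pd2(dba)3 (2.5 mol%), P(CH2tBu)3 (10 mol%), Cy2NMe (3 equiv), 10 (3 equiv), 1,4-dioxane, sealed tube, 80 then 100 °C; aq. citric acid
Reagents that add atoms: none
Why: Proposed new method: oxidative addition of Pd(0) into the C–Br bond of 7 and syn-carbopalladation of the enol ether of 10 place the aryl group on the oxygen-bearing carbon from the face opposite the ring methyl, and β-hydride elimination gives the trans-2-aryl-5-methyl-2,5-dihydrofuran 11; Pd(0), with the ammonium bromide as proton donor to the ring oxygen, should then ionise the allylic C–O bond at the methyl-bearing carbon to a π-allyl complex that is attacked by the para carbon of the phenol, which dearomatises ring B to the dienone and frees the carbinol OH. The first half is a Mizoroki–Heck arylation of a 2,3-dihydrofuran, and the second half is closest to the Tsuji–Trost opening of cyclic allylic ethers and to the Pd-catalysed dearomative para-C-allylation and cyclisation of para-alkylphenols that carry a meta tether; the merger of the two, and a plain dihydrofuran oxygen as leaving group, are the untested parts. Ring A closes in a six-membered mode by attack of the arene carbon on the distal allyl terminus (the near terminus would give a four-membered ring), and ionisation of the other, benzylic C–O bond leads to no closable ring and should be reversible. The carbinol centre is controlled by the methyl stereocentre of 10 in the Heck event, the methyl-bearing centre keeps the configuration of 10 by double inversion (ionisation anti to oxygen, outer-sphere attack anti to palladium), and the quaternary centre follows from closure through the half-chair in which the carbinol C–O bond stands perpendicular to the arene plane (no allylic strain with the ortho hydrogen) and the allyl methyl is pseudo-equatorial, which puts the angular methyl cis to both. The step needs arylation at the O-bearing alkene carbon (usual for electron-rich enol ethers), no Pd–H migration of the new double bond into the enol ether position (bulky trialkylphosphine and amine base), para instead of ortho attack of the phenol (larger HOMO coefficient at the para carbon and the precedent of the tethered para-alkylphenols) and an intact side-chain centre (carried as the carboxylate).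

Step 10
Reactants: 12 (2S)-2-[(5R,8S,8aS)-5-hydroxy-8,8a-dimethyl-3-oxo-3,5,8,8a-tetrahydronaphthalen-2-yl]propanoic acid
Product: 13 methyl (2S)-2-[(5R,8S,8aS)-5-hydroxy-8,8a-dimethyl-3-oxo-3,5,8,8a-tetrahydronaphthalen-2-yl]propanoate
Conditions: MeI, KHCO3, DMF, rt
Reagents that add atoms: iodomethane CI
Why: O-alkylation of the carboxylate (SN2 on iodomethane) under weakly basic conditions should give the methyl ester without touching the secondary alcohol or the α-stereocentre.

Step 11
Reactants: 13 methyl (2S)-2-[(5R,8S,8aS)-5-hydroxy-8,8a-dimethyl-3-oxo-3,5,8,8a-tetrahydronaphthalen-2-yl]propanoate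
Product: 14 methyl (2S)-2-[(5R,8S,8aS)-5-hydroxy-8,8a-dimethyl-3-oxo-3,5,6,7,8,8a-hexahydronaphthalen-2-yl]propanoate
Conditions: H2 (1 atm), RhCl(PPh3)3 (5 mol%), benzene, rt
Reagents that add atoms: none
Why: Homogeneous Rh(I) hydrogenation should reduce the cis-disubstituted isolated double bond of ring A much faster than the two trisubstituted conjugated double bonds of the dienone, and no stereocentre is formed or touched.

Step 12
Reactants: 14 methyl (2S)-2-[(5R,8S,8aS)-5-hydroxy-8,8a-dimethyl-3-oxo-3,5,6,7,8,8a-hexahydronaphthalen-2-yl]propanoate; 15 angelic acid [(2Z)-2-methylbut-2-enoic acid]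
Product: 17 methyl (2S)-2-[(5R,8S,8aS)-8,8a-dimethyl-5-{[(2Z)-2-methylbut-2-enoyl]oxy}-3-oxo-3,5,6,7,8,8a-hexahydronaphthalen-2-yl]propanoate, via angelic 2,4,6-trichlorobenzoic anhydride 16 (not isolated)
Conditions: 15, 2,4,6-trichlorobenzoyl chloride, Et3N, toluene, rt; then 14, 75 °C
Reagents that add atoms: none
Why: Yamaguchi-type esterification through the mixed anhydride without a nucleophilic catalyst acylates the hindered allylic alcohol at the angeloyl carbonyl and avoids the addition–elimination path that turns a (Z)-2-methylbut-2-enoate into the (E) isomer, and the carbinol configuration is retained because only the O–H bond reacts.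

**Compound list**

1 | 3-bromo-4-methylphenol | Cc1ccc(O)cc1Br | starting material
2 | 4-bromo-2-hydroxy-5-methylbenzaldehyde | Cc1cc(C=O)c(O)cc1Br | intermediate
3 | 4-bromo-2-[(tert-butyldimethylsilyl)oxy]-5-methylbenzaldehyde | Cc1cc(C=O)c(O[Si](C)(C)C(C)(C)C)cc1Br | intermediate
4 | (5-bromo-2-ethenyl-4-methylphenoxy)(tert-butyl)dimethylsilane | Cc1cc(C=C)c(O[Si](C)(C)C(C)(C)C)cc1Br | intermediate
5 | (2S)-2-[4-bromo-2-[(tert-butyldimethylsilyl)oxy]-5-methylphenyl]propanal | Cc1cc([C@H](C)C=O)c(O[Si](C)(C)C(C)(C)C)cc1Br | intermediate
6 | (2S)-2-[4-bromo-2-[(tert-butyldimethylsilyl)oxy]-5-methylphenyl]propanoic acid | Cc1cc([C@H](C)C(=O)O)c(O[Si](C)(C)C(C)(C)C)cc1Br | intermediate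
7 | (2S)-2-(4-bromo-2-hydroxy-5-methylphenyl)propanoic acid | Cc1cc([C@H](C)C(=O)O)c(O)cc1Br | intermediate
8 | (S)-2-methyloxirane | C[C@H]1CO1 | starting material
9 | (2S)-pent-4-yn-2-ol | C[C@H](O)CC#C | intermediate
10 | (2S)-2-methyl-2,3-dihydrofuran | C[C@H]1CC=CO1 | intermediate
11 | (2S)-2-{2-hydroxy-5-methyl-4-[(2R,5S)-5-methyl-2,5-dihydrofuran-2-yl]phenyl}propanoic acid | C[C@H]1C=C[C@H](c2cc(O)c([C@H](C)C(=O)O)cc2C)O1 | intermediate
12 | (2S)-2-[(5R,8S,8aS)-5-hydroxy-8,8a-dimethyl-3-oxo-3,5,8,8a-tetrahydronaphthalen-2-yl]propanoic acid | O[C@@H]1C=C[C@H](C)[C@@]2(C)C=C([C@H](C)C(=O)O)C(=O)C=C12 | intermediate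
13 | methyl (2S)-2-[(5R,8S,8aS)-5-hydroxy-8,8a-dimethyl-3-oxo-3,5,8,8a-tetrahydronaphthalen-2-yl]propanoate | O[C@@H]1C=C[C@H](C)[C@@]2(C)C=C([C@H](C)C(=O)OC)C(=O)C=C12 | intermediate
14 | methyl (2S)-2-[(5R,8S,8aS)-5-hydroxy-8,8a-dimethyl-3-oxo-3,5,6,7,8,8a-hexahydronaphthalen-2-yl]propanoate | O[C@@H]1CC[C@H](C)[C@@]2(C)C=C([C@H](C)C(=O)OC)C(=O)C=C12 | intermediate
15 | angelic acid [(2Z)-2-methylbut-2-enoic acid] | C/C=C(/C)C(=O)O | starting material
16 | (2Z)-2-methylbut-2-enoic 2,4,6-trichlorobenzoic anhydride | C/C=C(/C)C(=O)OC(=O)c1c(Cl)cc(Cl)cc1Cl | intermediate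
17 | methyl (2S)-2-[(5R,8S,8aS)-8,8a-dimethyl-5-{[(2Z)-2-methylbut-2-enoyl]oxy}-3-oxo-3,5,6,7,8,8a-hexahydronaphthalen-2-yl]propanoate | C/C=C(/C)C(=O)O[C@@H]1CC[C@H](C)[C@@]2(C)C=C([C@H](C)C(=O)OC)C(=O)C=C12 | target

**Summary**

Total step count: 12. Longest linear sequence: 10 (steps 1–6 and 9–12); steps 7 and 8 form the second branch.

Steps most likely to fail:

1. Step 9 (Proposed new method). Several processes may go wrong:
   - The dihydrofuran ring may fail to open, so that the Heck adduct 11 accumulates or its double bond migrates into the enol ether position and the methyl-bearing centre is lost.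
   - The benzylic C–O bond may ionise instead, or the π-allyl complex may change face, which would scramble the carbinol or the methyl-bearing centre.
   - The phenol may close through its ortho carbon and rearomatise.

2. Step 4. The bulky ortho-silyloxy group may lower the branched-to-linear ratio or the face selectivity of the hydroformylation, and the α-aryl aldehyde may racemise on handling. The fallback sets out from 4 and comes back at 5. Ni-catalysed asymmetric hydrovinylation (ethylene, [(allyl)NiBr]2, chiral phosphoramidite, NaBArF4, CH2Cl2, −70 °C) should give [5-bromo-2-[(2R)-but-3-en-2-yl]-4-methylphenoxy](tert-butyl)dimethylsilane F1. Ozonolysis (O3, CH2Cl2, −78 °C; PPh3) should give 5, which is oxidised at once as in step 5.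

3. Step 12. The (Z)-acyl group may isomerise to the (E) isomer during activation, and the pseudo-axial allylic hydroxyl may acylate slowly, which leaves time for base-induced isomerisation of the γ-hydroxy enone. The fallback sets out from 14 and comes back at 17. DCC/DMAP coupling with 2-[bis(2,2,2-trifluoroethoxy)phosphoryl]propanoic acid F2 (LiOH saponification of its commercial methyl ester) should give the phosphonate ester F3. Still–Gennari olefination (KHMDS, 18-crown-6, THF, −78 °C; acetaldehyde) should then build the (Z)-2-methylbut-2-enoate directly.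

Further compounds
F1 | step 4 | [5-bromo-2-[(2R)-but-3-en-2-yl]-4-methylphenoxy](tert-butyl)dimethylsilane | Cc1cc([C@H](C)C=C)c(O[Si](C)(C)C(C)(C)C)cc1Br
F2 | step 12 | 2-[bis(2,2,2-trifluoroethoxy)phosphoryl]propanoic acid | CC(C(=O)O)P(=O)(OCC(F)(F)F)OCC(F)(F)F
F3 | step 12 | methyl (2S)-2-[(5R,8S,8aS)-5-{2-[bis(2,2,2-trifluoroethoxy)phosphoryl]propanoyloxy}-8,8a-dimethyl-3-oxo-3,5,6,7,8,8a-hexahydronaphthalen-2-yl]propanoate | CC(C(=O)O[C@@H]1CC[C@H](C)[C@@]2(C)C=C([C@H](C)C(=O)OC)C(=O)C=C12)P(=O)(OCC(F)(F)F)OCC(F)(F)F
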